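# Proposed synthesis of furospongin-4

## Retrosynthetic overview

1. Chain numbering: C1 (CO2Me) to C17 (CH2 on the furan), with the free carboxyl on C6. The hard feature is the C5–C6(CO2H)=C7–C8 unit with CO2H cis to C8 (6Z), the geometry a stabilised-ylide olefination does not give. It is read as the transposed allyl system of a Morita–Baylis–Hillman (MBH) alcohol.
2. Key disconnection C4–C5: an orthoester Claisen [3,3] shift of MBH alcohol 13 (O on C7, CH2= at C5) forms C4–C5, moves the olefin to C6=C7 and sets 6Z through a chair. The precursor comes in one step (C6–C7) from aldehyde 11 and tert-butyl acrylate.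
3. C2=C3 by Wittig olefination of the C3 aldehyde derived from the Claisen ester. The C6 acid is freed last from its tert-butyl ester, and C1 stays a methyl ester.
4. C7–C16 with both E olefins (C10=C11, C14=C15) come from (2E,6E)-farnesyl acetate, whose terminal olefin is cut to the C7 aldehyde via the epoxide. C16–C17 is made by copper-catalysed coupling with a 3-furylmethyl Grignard reagent.
5. Rings: none is formed. The furan is bought in with furan-3-ylmethanol, and the only other ring, a transient epoxide (step 2), is cleaved in step 5.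

Key step: step 7

Remark: furospongin-4 has no stereocentre, so "single enantiomer" is read as the single geometric isomer (2E,6Z,10E,14E) of the SMILES. Racemic or unassigned centres occur only in intermediates and are erased in steps 5, 7 and 8.

## Route

Step 1
Reactants: 1 furan-3-ylmethanol
Product: 3 furan-3-ylmethyl chloride, via mesylate 2 (not isolated)
Conditions: MsCl, LiCl, 2,4,6-collidine, DMF, 0 °C; extracted cold and used at once
Reagents that add atoms: lithium chloride [Li+].[Cl-]; methanesulfonyl chloride CS(=O)(=O)Cl (its sulfonyl group stays only in 2)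
Why: Chlorination through the mesylate formed in situ (SN2 by chloride) runs under non-acidic conditions that the acid-sensitive furan should tolerate.

Step 2
Reactants: 4 (2E,6E)-farnesyl acetate
Product: 6 (2E,6E)-10,11-epoxy-3,7,11-trimethyldodeca-2,6-dien-1-ol, via bromohydrin acetate 5 (not isolated)
Conditions: NBS (1.1 equiv), THF–H2O, 0 °C; then K2CO3, MeOH, rt
Reagents that add atoms: water O; N-bromosuccinimide O=C1CCC(=O)N1Br (its bromine stays only in 5)
Why: Terminal-selective bromohydrin formation in aqueous THF (water opens the bromonium ion at the tertiary carbon), then base-induced epoxide closure with methanolysis of the acetate; the new centre is racemic and is erased in step 5.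

Step 3
Reactants: 6 (2E,6E)-10,11-epoxy-3,7,11-trimethyldodeca-2,6-dien-1-ol
Product: 8 (2E,6E)-10,11-epoxyfarnesyl bromide, via allylic mesylate 7 (not isolated)
Conditions: MsCl, Et3N, THF, −45 °C; then LiBr, THF, −45 to 0 °C
Reagents that add atoms: lithium bromide [Li+].[Br-]; methanesulfonyl chloride CS(=O)(=O)Cl (its sulfonyl group stays only in 7)
Why: Mesylation and SN2 displacement by bromide at low temperature should give the primary allylic bromide without allylic transposition or opening of the trisubstituted epoxide.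

Step 4
Reactants: 3 furan-3-ylmethyl chloride; 8 (2E,6E)-10,11-epoxyfarnesyl bromide
Product: 10 3-[(3E,7E)-10-(3,3-dimethyloxiran-2-yl)-4,8-dimethyldeca-3,7-dien-1-yl]furan, via Grignard reagent 9 (not isolated)
Conditions: 3 (1.5 equiv), Mg, THF, 0 °C; then 8, Li2CuCl4 (5 mol %), THF, −78 to 0 °C
Reagents that add atoms: magnesium [Mg] (stays only in 9)
Why: Copper-catalysed cross-coupling of a 3-furylmethyl Grignard reagent with a primary allylic bromide should occur at the α-carbon (C16–C17) with retention of the E olefin, and the hindered epoxide should survive at or below 0 °C.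

Step 5
Reactants: 10 3-[(3E,7E)-10-(3,3-dimethyloxiran-2-yl)-4,8-dimethyldeca-3,7-dien-1-yl]furan
Product: 11 (4E,8E)-11-(furan-3-yl)-4,8-dimethylundeca-4,8-dienal
Conditions: H5IO6 (1.2 equiv), THF–H2O, 0 °C
Reagents that add atoms: none
Why: Periodic acid opens the epoxide to the glycol and cleaves it in the same flask (Malaprade cleavage), removing the terminal carbons as acetone and leaving the C7 aldehyde; the racemic centre disappears.

Step 6
Reactants: 11 (4E,8E)-11-(furan-3-yl)-4,8-dimethylundeca-4,8-dienal; 12 tert-butyl acrylate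
Product: 13 tert-butyl (6E,10E)-13-(furan-3-yl)-3-hydroxy-6,10-dimethyl-2-methylidenetrideca-6,10-dienoate
Conditions: quinuclidine (0.5 equiv), MeOH (0.75 equiv), neat in 12 (3 equiv), rt, several days
Reagents that add atoms: none
Why: Morita–Baylis–Hillman reaction: the amine–acrylate zwitterionic enolate adds to the aldehyde and the catalyst is expelled, forming C6–C7; the carbinol centre is racemic and is consumed in step 7.

Step 7
Reactants: 13 tert-butyl (6E,10E)-13-(furan-3-yl)-3-hydroxy-6,10-dimethyl-2-methylidenetrideca-6,10-dienoate; 14 triethyl orthoacetate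
Product: 17 (2Z)-1-tert-butyl 5-ethyl 2-[(4E,8E)-11-(furan-3-yl)-4,8-dimethylundeca-4,8-dien-1-ylidene]pentanedioate, via mixed orthoester 15 (not isolated), via ketene acetal 16 (not isolated)
Conditions: MeC(OEt)3 (7 equiv), EtCO2H (0.1 equiv), 140 °C, EtOH distilled off
Reagents that add atoms: none
Why: Johnson orthoester Claisen rearrangement: acid-catalysed exchange gives mixed orthoester 15, loss of ethanol gives ketene acetal 16, and its concerted [3,3]-sigmatropic shift forms the C4–C5 bond at the methylidene carbon while C7–O breaks and the olefin moves from C5=C6 to C6=C7. The closest known reaction type is the orthoester Claisen rearrangement of 2-substituted secondary allylic alcohols to trisubstituted olefins, which has been applied to 3-hydroxy-2-methylidene esters of this kind. No ring is closed and no stereocentre is formed (the racemic carbinol centre is consumed); the element to control is the C6=C7 geometry. In the chair transition state the C8 chain on the carbinol carbon should sit pseudo-equatorial, because the pseudo-axial position meets a 1,3-diaxial clash with the ethoxy group on the ketene acetal carbon; this puts C8 trans to the new C5 chain and therefore cis to the ester, which is the 6Z geometry. The tert-butyl ester, the furan and the two isolated E olefins should be inert to catalytic propionic acid at 140 °C.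

Step 8
Reactants: 17 (2Z)-1-tert-butyl 5-ethyl 2-[(4E,8E)-11-(furan-3-yl)-4,8-dimethylundeca-4,8-dien-1-ylidene]pentanedioate
Product: 19 tert-butyl (2Z,6E,10E)-13-(furan-3-yl)-6,10-dimethyl-2-(3-oxopropyl)trideca-2,6,10-trienoate, via aluminium hemiacetal 18 (not isolated)
Conditions: DIBAL-H (1.05 equiv), CH2Cl2, −78 °C; MeOH, then aq. Rochelle salt
Reagents that add atoms: diisobutylaluminium hydride CC(C)C[AlH]CC(C)C (its aluminium and isobutyl groups stay only in 18)
Why: Partial ester reduction with DIBAL-H: the unhindered saturated ethyl ester should be reduced to the hemiacetal 18, stable at −78 °C, which gives the aldehyde on work-up, while the conjugated, α-branched tert-butyl ester is too hindered to react.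

Step 9
Reactants: 19 tert-butyl (2Z,6E,10E)-13-(furan-3-yl)-6,10-dimethyl-2-(3-oxopropyl)trideca-2,6,10-trienoate; 20 methyl 2-(triphenylphosphoranylidene)propanoate
Product: 21 tert-butyl (2Z,6E,10E)-13-(furan-3-yl)-2-[(3E)-5-methoxy-4-methyl-5-oxopent-3-en-1-yl]-6,10-dimethyltrideca-2,6,10-trienoate
Conditions: 20 (1.3 equiv), CH2Cl2, rt to 40 °C
Reagents that add atoms: none
Why: Wittig olefination with a stabilised α-methyl ylide should give the E-configured 2-methyl enoate (C2=C3) and leave the tert-butyl ester and the Z acrylate untouched.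

Step 10
Reactants: 21 tert-butyl (2Z,6E,10E)-13-(furan-3-yl)-2-[(3E)-5-methoxy-4-methyl-5-oxopent-3-en-1-yl]-6,10-dimethyltrideca-2,6,10-trienoate
Product: 23 furospongin-4, via trimethylsilyl ester 22 (not isolated)
Conditions: TMSOTf (2.5 equiv), 2,6-lutidine (4 equiv), CH2Cl2, 0 °C; then pH 5 aqueous buffer
Reagents that add atoms: trimethylsilyl trifluoromethanesulfonate C[Si](C)(C)OS(=O)(=O)C(F)(F)F (its silyl group stays only in 22)
Why: Silyl-triflate cleavage of the tert-butyl ester (O-silylation, loss of the tert-butyl cation as isobutene to the hindered base) avoids protic acid that the furan and the 1,5-diene chain would not tolerate; silyl ester 22 hydrolyses on work-up and the methyl ester is not touched.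

## Compound list

1 | furan-3-ylmethanol | OCc1ccoc1 | starting material
2 | furan-3-ylmethyl methanesulfonate | CS(=O)(=O)OCc1ccoc1 | intermediate (not isolated)
3 | furan-3-ylmethyl chloride | ClCc1ccoc1 | intermediate
4 | (2E,6E)-farnesyl acetate | CC(=O)OC/C=C(C)/CC/C=C(C)/CCC=C(C)C | starting material
5 | (2E,6E)-10-bromo-11-hydroxy-3,7,11-trimethyldodeca-2,6-dien-1-yl acetate (racemic) | CC(=O)OC/C=C(C)/CC/C=C(C)/CCC(Br)C(C)(C)O | intermediate (not isolated)
6 | (2E,6E)-10,11-epoxy-3,7,11-trimethyldodeca-2,6-dien-1-ol (racemic) | OC/C=C(C)/CC/C=C(C)/CCC1OC1(C)C | intermediate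
7 | (2E,6E)-10,11-epoxyfarnesyl methanesulfonate (racemic) | CS(=O)(=O)OC/C=C(C)/CC/C=C(C)/CCC1OC1(C)C | intermediate (not isolated)
8 | (2E,6E)-10,11-epoxyfarnesyl bromide (racemic) | BrC/C=C(C)/CC/C=C(C)/CCC1OC1(C)C | intermediate
9 | (furan-3-ylmethyl)magnesium chloride | Cl[Mg]Cc1ccoc1 | intermediate (not isolated)
10 | 3-[(3E,7E)-10-(3,3-dimethyloxiran-2-yl)-4,8-dimethyldeca-3,7-dien-1-yl]furan (racemic) | CC1(C)OC1CC/C(C)=C/CC/C(C)=C/CCc1ccoc1 | intermediate
11 | (4E,8E)-11-(furan-3-yl)-4,8-dimethylundeca-4,8-dienal | O=CCC/C(C)=C/CC/C(C)=C/CCc1ccoc1 | intermediate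
12 | tert-butyl acrylate | C=CC(=O)OC(C)(C)C | starting material
13 | tert-butyl (6E,10E)-13-(furan-3-yl)-3-hydroxy-6,10-dimethyl-2-methylidenetrideca-6,10-dienoate (racemic) | C=C(C(=O)OC(C)(C)C)C(O)CC/C(C)=C/CC/C(C)=C/CCc1ccoc1 | intermediate
14 | triethyl orthoacetate | CCOC(C)(OCC)OCC | starting material
15 | tert-butyl (6E,10E)-3-(1,1-diethoxyethoxy)-13-(furan-3-yl)-6,10-dimethyl-2-methylidenetrideca-6,10-dienoate (racemic) | C=C(C(=O)OC(C)(C)C)C(OC(C)(OCC)OCC)CC/C(C)=C/CC/C(C)=C/CCc1ccoc1 | intermediate (not isolated)
16 | tert-butyl (6E,10E)-3-[(1-ethoxyethenyl)oxy]-13-(furan-3-yl)-6,10-dimethyl-2-methylidenetrideca-6,10-dienoate (racemic) | C=C(C(=O)OC(C)(C)C)C(OC(=C)OCC)CC/C(C)=C/CC/C(C)=C/CCc1ccoc1 | intermediate (not isolated)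
17 | (2Z)-1-tert-butyl 5-ethyl 2-[(4E,8E)-11-(furan-3-yl)-4,8-dimethylundeca-4,8-dien-1-ylidene]pentanedioate | CCOC(=O)CC/C(=C/CC/C(C)=C/CC/C(C)=C/CCc1ccoc1)C(=O)OC(C)(C)C | intermediate
18 | diisobutylaluminium hemiacetal of 17 at the ethyl ester carbon | CCOC(O[Al](CC(C)C)CC(C)C)CC/C(=C/CC/C(C)=C/CC/C(C)=C/CCc1ccoc1)C(=O)OC(C)(C)C | intermediate (not isolated)
19 | tert-butyl (2Z,6E,10E)-13-(furan-3-yl)-6,10-dimethyl-2-(3-oxopropyl)trideca-2,6,10-trienoate | O=CCC/C(=C/CC/C(C)=C/CC/C(C)=C/CCc1ccoc1)C(=O)OC(C)(C)C | intermediate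
20 | methyl 2-(triphenylphosphoranylidene)propanoate | COC(=O)C(C)=P(c1ccccc1)(c1ccccc1)c1ccccc1 | starting material
21 | tert-butyl (2Z,6E,10E)-13-(furan-3-yl)-2-[(3E)-5-methoxy-4-methyl-5-oxopent-3-en-1-yl]-6,10-dimethyltrideca-2,6,10-trienoate | COC(=O)/C(C)=C/CC/C(=C/CC/C(C)=C/CC/C(C)=C/CCc1ccoc1)C(=O)OC(C)(C)C | intermediate
22 | trimethylsilyl (2Z,6E,10E)-13-(furan-3-yl)-2-[(3E)-5-methoxy-4-methyl-5-oxopent-3-en-1-yl]-6,10-dimethyltrideca-2,6,10-trienoate | COC(=O)/C(C)=C/CC/C(=C/CC/C(C)=C/CC/C(C)=C/CCc1ccoc1)C(=O)O[Si](C)(C)C | intermediate (not isolated)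
23 | furospongin-4, (2Z,6E,10E)-13-(furan-3-yl)-2-[(3E)-5-methoxy-4-methyl-5-oxopent-3-en-1-yl]-6,10-dimethyltrideca-2,6,10-trienoic acid | COC(=O)/C(C)=C/CC/C(=C/CC/C(C)=C/CC/C(C)=C/CCc1ccoc1)C(=O)O | target

## Step count and risks

Total step count: 10. Longest linear sequence: 9 steps (4 to 23, steps 2–10); step 1 is a one-step side branch.

Steps most likely to fail:

Step 6. The addition of the hindered tert-butyl acrylate to an enolisable aliphatic aldehyde may be so slow that self-aldol condensation and slow decay of the aldehyde compete. The fallback sets out from 11 and comes back at 13, and replaces the amine-catalysed process by a stoichiometric vinylalumination. Hydroalumination of tert-butyl propiolate with DIBAL-H in the presence of N-methylmorpholine N-oxide (THF, 0 °C) should give tert-butyl 2-(diisobutylalumanyl)prop-2-enoate F1. This adds to 11 at room temperature to give the aluminium alkoxide tert-butyl (6E,10E)-3-[(diisobutylalumanyl)oxy]-13-(furan-3-yl)-6,10-dimethyl-2-methylidenetrideca-6,10-dienoate F2, and aqueous work-up releases 13.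

Step 8. The reduction may run past the aldehyde stage, or the hydride may fail to distinguish the two esters. The fallback sets out from 17 and comes back at 19, and uses a reduction–oxidation relay instead of a partial reduction. LiBH4 (THF, 1 equiv MeOH, 0 °C), which does not attack tert-butyl esters, should reduce the ethyl ester fully to tert-butyl (2Z,6E,10E)-13-(furan-3-yl)-2-(3-hydroxypropyl)-6,10-dimethyltrideca-2,6,10-trienoate F3. Dess–Martin oxidation (NaHCO3, CH2Cl2) then gives 19.

Step 7. Part of the material may rearrange through the chair with the C8 chain pseudo-axial, eroding the 6Z geometry, or the allylic alcohol may undergo acid-promoted transposition before the sigmatropic shift. The fallback sets out from 11 and comes back at 17, by-passing 13, and builds C6=C7 by a Z-selective Horner–Wadsworth–Emmons olefination with a diaryl phosphonate. Diphenyl phosphite and tert-butyl bromoacetate (Et3N, CH2Cl2) give tert-butyl 2-(diphenoxyphosphoryl)acetate F4. Base-catalysed conjugate addition of F4 to ethyl acrylate (cat. t-BuOK, THF, 0 °C) gives 1-tert-butyl 5-ethyl 2-(diphenoxyphosphoryl)pentanedioate F5. Its sodium salt (NaH, THF, −78 to 0 °C) should condense with 11 to give 17, the diaryloxyphosphoryl group favouring the acrylate with the ester cis to the aldehyde-derived chain.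

Further compounds

F1 | step 6 | tert-butyl 2-(diisobutylalumanyl)prop-2-enoate | C=C(C(=O)OC(C)(C)C)[Al](CC(C)C)CC(C)C
F2 | step 6 | tert-butyl (6E,10E)-3-[(diisobutylalumanyl)oxy]-13-(furan-3-yl)-6,10-dimethyl-2-methylidenetrideca-6,10-dienoate (racemic) | C=C(C(=O)OC(C)(C)C)C(O[Al](CC(C)C)CC(C)C)CC/C(C)=C/CC/C(C)=C/CCc1ccoc1
F3 | step 8 | tert-butyl (2Z,6E,10E)-13-(furan-3-yl)-2-(3-hydroxypropyl)-6,10-dimethyltrideca-2,6,10-trienoate | OCCC/C(=C/CC/C(C)=C/CC/C(C)=C/CCc1ccoc1)C(=O)OC(C)(C)C
F4 | step 7 | tert-butyl 2-(diphenoxyphosphoryl)acetate | CC(C)(C)OC(=O)CP(=O)(Oc1ccccc1)Oc1ccccc1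
F5 | step 7 | 1-tert-butyl 5-ethyl 2-(diphenoxyphosphoryl)pentanedioate (racemic) | CCOC(=O)CCC(C(=O)OC(C)(C)C)P(=O)(Oc1ccccc1)Oc1ccccc1
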